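- The constants of the steps were hidden from me, so I looked for something that stayed constant without them, and found the units: ends turned dead by a side step still counted as ends, so with [Oth] = 0.088 M and [Oth2] = 0.0880 M the units equalled the Oth charged, and each link took away one chain.
- The average chain length was therefore one over the share of units not linked, the Carothers relation with the Tgt share as the extent of reaction, and Tgt became the reading to watch.

| flask | Oth | Oth2 | Oth3 | remark | time |
|---|---|---|---|---|---|
| delta | 0.088 M | 0.088 M | 0.88 mM | run made earlier |  |
| alpha | 0.088 M | 0.088 M | 3.5 mM | run made earlier |  |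
| gamma | 0.13 M | 0.088 M | 1.76 mM | run made earlier |  |
| blue | 0.088 M | 0.0880 M | 1.76 mM |  | 50 min |
| grey | 0.088 M | 0.0880 M | 1.76 mM |  | 12 min |

| run | time / min | Tgt / % | Oth / % |
|---|---|---|---|
| delta | 2.50 | 82.2 | 14.7 |
| delta | 4.00 | 81.3 | 18.2 |
| delta | 6.00 | 79.0 | 18.5 |
| delta | 8.00 | 78.1 | 19.6 |
| delta | 12.0 | 74.6 | 23.0 |
| delta | 20.0 | 69.0 | 26.6 |
| delta | 30.0 | 63.9 | 30.2 |
| alpha | 2.50 | 81.0 | 13.3 |
| alpha | 4.00 | 79.4 | 15.8 |
| alpha | 6.00 | 77.5 | 15.4 |
| alpha | 8.00 | 76.8 | 15.4 |
| alpha | 12.0 | 73.9 | 21.0 |
| alpha | 20.0 | 68.6 | 26.7 |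
| alpha | 30.0 | 61.6 | 26.7 |
| gamma | 6.00 | 62.4 | 34.5 |
| gamma | 12.0 | 59.9 | 35.1 |
| gamma | 20.0 | 58.4 | 36.0 |
| gamma | 25.0 | 55.1 | 34.1 |
| gamma | 30.0 | 53.2 | 35.5 |

(standard deviation of a reading: 1 percentage point)

- each molecule carries two end groups: a chain counts once for every two ends that are left, dead ends included; the units are half of the end groups of the two monomers charged
- the numbers in the tables scatter by 1 percentage point (one standard deviation)
- steps that have been proposed: Oth + Oth3 -> Oth.Oth3; Oth + Oth2 <-> Tgt + Lvg; Oth2 -> Sid2; Oth -> Sid

- which of the two ends with the longer chains by the average number of monomer units in a chain (unreacted monomers counted as chains of one) ("neither" if they lie within 10 %) (blue / grey / neither)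
- average number of monomer units in a chain (unreacted monomers counted as chains of one) at the end, blue
- average number of monomer units in a chain (unreacted monomers counted as chains of one) at the end, grey

- I turned the question round and asked what blue needed in order to tie with grey. Grey stopped at 12 min, where delta read 74.6 % and alpha 73.9 %, with Oth3 charges on either side of grey's 1.76 mM. Their mean of 74.2 % gave me chains of 3.88 units.
- To lie within 10 % of that length, blue needed 3.50 units, so I named the tie share, the Tgt share at which a flask's chains fall short of grey's by exactly the margin: 71.4 %.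
- But blue ran to 50 min, and at 30.0 min delta read 63.9 % and alpha 61.6 %, both lower than the tie share, while delta had fallen from 82.2 % at its first reading. A tie therefore asked blue to hold, at 50 min, a Tgt share 7.5 percentage points above delta's reading at 30.0 min, against the direction of these readings.
- The forecast, made from the same runs, held that “Oth2 is bled away irreversibly, so links revert”. It named grey and gave 2.2 (2 to 2.45) for blue and 3.9 (3.7 to 4.1) for grey.
- The simulation ended with grey longer, at 3.89 units in grey against 2.20 in blue, under these steps:

    Oth + Oth3 → Oth.Oth3 (k = 3.40 /M/s)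
    Oth + Oth2 ⇌ Tgt + Lvg (K = 39.0, k = 53.0 /M/s)
    Oth2 → Sid2 (k = 0.00280 /s)
    Oth → Sid (k = 1.50 × 10⁻⁴ /s)

- Blue held Tgt 54.5 % at 50.0 min, which was 17 points under the tie share of 71.4 %. In grey at 12.0 min the link step relaxed, both ways together, with a half-life of 0.463 s, far shorter than the 4.1 min half-life of Oth2 turning into Sid2, taken at 0.00212 min. Free Oth2 stood at 6.47 % of its charge in grey at 12.0 min and at 2.39 % in blue at 50.0 min. Grey read at 3.0 min held Tgt 82.2 %, above the tie share, with chains of 5.63 units.

The runs come from a simulation with made-up constants; scatter was added.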